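The numbers were drawn at random within sensible limits; the rest is arithmetic.

Count the second nucleophile by what is left of it.

    substrate → open intermediate (k1 = 4.6 × 10⁻⁴ s⁻¹)
    first nucleophile + open intermediate ⇌ target (K2 = 130 L mol⁻¹, k2 = 0.58 L mol⁻¹ s⁻¹)
    second nucleophile + open intermediate → other capture product (k3 = 1.0 L mol⁻¹ s⁻¹)
    open intermediate → solvolysis product (k4 = 0.020 s⁻¹)
    crystals ⇌ target, rate k5*(cs5 - [target]) while solid is left; crystals form when [target] > cs5 (cs5 = 19 mM, k5 = 0.089 s⁻¹)
    open intermediate + capture agent → trapped intermediate (k6 = 0.0011 L mol⁻¹ s⁻¹)

substrate 0.068 M; first nucleophile 1.30 equiv; second nucleophile 1.20 equiv; capture agent 6.80 mM; time 12 h

- target is meant together with its crystals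
- solid, in amounts per volume of the solution: crystals
- the reaction counts as stopped when no species that holds the substrate changes by six tenths of a point or more over the second half of the time
- run time (flask): 12 h

1. the state of affairs at 12 h: stopped, and by what, or still going (it is still moving / the second nucleophile has run out first / the first nucleophile has run out first / forward and back rates have come level / all of the substrate has reacted)
2. how much of the substrate has reacted by 12 h
3. how much other capture product there is at 12 h, in percent of the substrate charged

The substrate opens with a half-life of 0.42 h, short against 12 h, so by reckoning >99.9 % of it has reacted. With the substrate and second nucleophile at their charges, the open intermediate is reckoned near 0.308 mM, and the target in balance with it near 3.54 mM, which is less than the solubility 19 mM, so no crystals are expected. The target gives its material back through the open intermediate. The capture agent offers 7.48 × 10⁻⁶ s⁻¹ against 0.020 s⁻¹ for solvolysis, so two exits count.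

Their contest is one number, the level concentration 20.0 mM: the concentration of second nucleophile at which capture and solvolysis run equally fast. Both steps draw on the same open intermediate, so its concentration cancels. The logarithm of the fraction of second nucleophile left, with its sign turned, equals the solvolysis product made divided by the level concentration. The charge of 81.6 mM exceeds the substrate, so the substrate is the limiting reagent, and what it feeds is split between the nucleophile consumed and the solvolysis product. Newton steps on that balance from 0.5 give a fraction left of 39.0 %, then 39.5 %, and so 72.7 % other capture product.

The second way counts the fraction made, in two equal portions of substrate. The capture share is 80.3 % at the charge and 73.1 % midway, which gives 76.7 %. This way cheats, and its figure is higher: each portion is counted at its opening share while the nucleophile falls within it. The fraction left needs no portions.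

The forecast says that all of the substrate has reacted, with 100 % conversion and 72.6 % other capture product, within 71.5 % to 73.5 %, holding that “the excess second nucleophile never runs out”.

In the simulation all of the substrate has reacted, with 100 % conversion and 72.6 % other capture product.

In this flask 39 % of the second nucleophile stands at the end, and through the level concentration that reads as 27.3 % solvolysis product against the simulated 27.3 %. For the neighbour flask with 0.300 equiv of second nucleophile, the balance gives 9.26 %, then 8.42 %, then 8.49 % of its charge left, and that neighbour flask holds 8.49 %. This flask has come to rest: 12 h spans 28.6 substrate half-lives, and its largest change from 6.00 h on is 0 percentage points. At ten times the time, other capture product stands at 72.6 %.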